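**Retrosynthetic overview**
1. Target 20 ⇐ nitro dialdehyde 18. The CO2H group is carried as CH2NO2 and unveiled in the last step without touching the neighbouring stereocentre.
2. 18 ⇐ Z-enynol 16. Ring A (the dihydrofuran, the only ring) is closed late by anti 5-exo-dig iodoetherification. C–I then becomes C–CHO with retention, which fixes the E-alkene.
3. 16 ⇐ δ-nitro ester 14. The ester and the ketone are reduced together and re-oxidised together.
4. Key bond C3–C4 of 14 ⇐ enynal 13 + nitrodiene 7. A chiral carbene makes the enal β-carbon a donor (homoenolate), which attacks the nitroalkene β-carbon. Both carbons are natural acceptors, and both stereocentres are set here.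
5. 13 ⇐ iodide 10 + enynol 11 (Sonogashira coupling, then oxidation). 7 ⇐ 1-methylcyclohexene (ozonolysis, α-methylenation, Henry reaction and dehydration).

Assumption: the facial sense of the triazolium catalyst is assigned by analogy; both enantiomers are sold, and the one that gives (3S,4R)-14 is used.

**Step 1**
Reactants: 1 1-methylcyclohexene
Product: 3 6-oxoheptanal, via secondary ozonide 2 (not isolated)
Conditions: O3, CH2Cl2, −78 °C; then Me2S, −78 °C → rt
Reagents that add atoms: ozone, [O-][O+]=O
Why: Criegee ozonolysis of the only alkene, followed by reductive cleavage of the ozonide with Me2S, opens the ring to the keto aldehyde; no stereocentre is formed.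

**Step 2**
Reactants: 3 6-oxoheptanal
Product: 4 2-methylidene-6-oxoheptanal
Conditions: 37 % aq. HCHO, pyrrolidine (10 mol %), EtCO2H (10 mol %), i-PrOH, 45 °C
Reagents that add atoms: formaldehyde, C=O
Why: In this organocatalytic α-methylenation (Mannich condensation then elimination) the aldehyde is activated by the amine much faster than the methyl ketone, and excess formaldehyde captures it before it can close onto the ketone.

**Step 3**
Reactants: 4 2-methylidene-6-oxoheptanal
Product: 7 (E)-6-methylidene-8-nitrooct-7-en-2-one, via nitro alcohol 5 (not isolated), via nitro mesylate 6 (not isolated)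
Conditions: MeNO2 (5 equiv), KOt-Bu (10 mol %), THF/t-BuOH, 0 °C; solvent swap; MsCl, Et3N, CH2Cl2, −20 → 0 °C
Reagents that add atoms: nitromethane, C[N+](=O)[O-]
Why: A Henry reaction under short, cold, kinetic conditions gives 1,2-addition to the enal (excess MeNO2 holds the base as nitronate, so the ketone is not enolised), and mesylation with E1cB elimination then gives the favoured E-nitroalkene.

**Step 4**
Reactants: 8 ethyl (Z)-3-iodoacrylate
Product: 10 (Z)-4-iodo-2-methylbut-3-en-2-ol, via Z-iodo enone 9 (not isolated)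
Conditions: MeMgBr (2.5 equiv), Et2O, −78 → 0 °C; aqueous work-up
Reagents that add atoms: methylmagnesium bromide, C[Mg]Br
Why: Double Grignard addition to the ester is used because MeMgBr does not undergo iodine–magnesium exchange or addition–elimination at low temperature, so the Z-vinyl iodide survives.

**Step 5**
Reactants: 10 (Z)-4-iodo-2-methylbut-3-en-2-ol; 11 (E)-pent-2-en-4-yn-1-ol
Product: 12 (2E,6Z)-8-methylnona-2,6-dien-4-yne-1,8-diol
Conditions: PdCl2(PPh3)2 (2 mol %), CuI (4 mol %), Et3N, THF, 0 °C → rt
Reagents that add atoms: none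
Why: Sonogashira coupling of a vinyl iodide proceeds with retention of both alkene geometries, and at or below room temperature Z-enynols of this type can be isolated before they cyclise.

**Step 6**
Reactants: 12 (2E,6Z)-8-methylnona-2,6-dien-4-yne-1,8-diol
Product: 13 (2E,6Z)-8-hydroxy-8-methylnona-2,6-dien-4-ynal
Conditions: MnO2, CH2Cl2, rt
Reagents that add atoms: none
Why: Neutral MnO2 allylic oxidation converts only the primary allylic alcohol, since the tertiary carbinol cannot be oxidised.

**Step 7 (key step)**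
Reactants: 13 (2E,6Z)-8-hydroxy-8-methylnona-2,6-dien-4-ynal; 7 (E)-6-methylidene-8-nitrooct-7-en-2-one
Product: 14 methyl (3S,4R)-3-[(3Z)-5-hydroxy-5-methylhex-3-en-1-yn-1-yl]-5-methylidene-4-(nitromethyl)-9-oxodecanoate
Conditions: (5aR,10bS)-2-mesityl-5a,10b-dihydro-4H,6H-indeno[2,1-b][1,2,4]triazolo[4,3-d][1,4]oxazin-2-ium chloride (15 mol %), i-Pr2NEt (30 mol %), MeOH (10 equiv), THF, 0 °C → rt, 7 added slowly
Reagents that add atoms: methanol, CO
Why: In this NHC-catalysed homoenolate conjugate addition with redox esterification the carbene adds to the formyl group of 13 and turns its β-carbon, normally an acceptor, into a donor that attacks the acceptor β-carbon of nitroalkene 7 in 1,4-fashion; the open antiperiplanar approach of E-homoenolate and E-nitroalkene gives the anti pair, the aminoindanol wall selects the face so that both stereocentres (3S,4R) are set, and MeOH frees the catalyst as the methyl ester forms.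

**Step 8**
Reactants: 14 δ-nitro ester
Product: 15 (3S,4R)-3-[(3Z)-5-hydroxy-5-methylhex-3-en-1-yn-1-yl]-5-methylidene-4-(nitromethyl)decane-1,9-diol (C9 epimers)
Conditions: LiBH4 (4 equiv), MeOH (additive), THF, 0 °C → rt; aq. NH4Cl at 0 °C
Reagents that add atoms: none
Why: Borohydride reduction takes the ester and the ketone together while the nitro group (parked as its nitronate) and all π-bonds are untouched; the new C9 carbinol centre does not matter because step 9 removes it.

**Step 9**
Reactants: 15 triol
Product: 16 (3S,4R)-3-[(3Z)-5-hydroxy-5-methylhex-3-en-1-yn-1-yl]-5-methylidene-4-(nitromethyl)-9-oxodecanal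
Conditions: Dess–Martin periodinane (2.5 equiv), CH2Cl2, 0 °C → rt; work-up at pH 7
Reagents that add atoms: none
Why: Base-free Dess–Martin oxidation converts the primary and secondary alcohols in one operation, leaves the tertiary alcohol alone, and avoids the base that would trigger an intramolecular Henry reaction of the δ-nitro aldehyde.

**Step 10**
Reactants: 16 keto aldehyde enynol
Product: 18 (3S,4R)-3-[(1E)-1-(5,5-dimethylfuran-2(5H)-ylidene)-2-oxoethyl]-5-methylidene-4-(nitromethyl)-9-oxodecanal, via E-iodoalkylidene dihydrofuran 17 (not isolated)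
Conditions: NIS (1.0 equiv), THF, −20 → 0 °C, dark; then Pd(PPh3)4 (5 mol %), CO (3 atm), Bu3SnH (1.1 equiv, syringe pump), 50 °C
Reagents that add atoms: carbon monoxide, [C-]#[O+]
Why: Electrophilic 5-exo-dig iodoetherification, favoured over 6-endo closure by the gem-dimethyl carbinol, adds O and I anti across the alkyne, and Stille-type reductive carbonylation (formylation) at zerovalent palladium replaces iodine by CHO with retention, so CHO ends trans to the ring oxygen (E) under neutral conditions.

**Step 11**
Reactants: 18 nitro dialdehyde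
Product: 20 (2R,3S)-3-[(1E)-1-(5,5-dimethylfuran-2(5H)-ylidene)-2-oxoethyl]-5-oxo-2-(6-oxohept-1-en-2-yl)pentanoic acid, via nitrolic acid 19 (not isolated)
Conditions: NaNO2 (3 equiv), AcOH (10 equiv), DMSO, 35 °C
Reagents that add atoms: sodium nitrite, [Na+].[O-]N=O
Why: In this nitrosative Nef-type oxidation of a primary nitroalkane the nitro carbon is nitrosated to the nitrolic acid, which collapses to the acid with loss of N2O; the adjacent C–H is never acidified, so the stereocentre is kept, and the large excess of AcOH keeps free nitronate too short-lived for 5-exo Henry closure onto the aldehydes.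

**Compound list**
1 | 1-methylcyclohexene | CC1=CCCCC1 | starting material
2 | 1-methyl-7,8,9-trioxabicyclo[4.2.1]nonane (secondary ozonide) | CC12CCCCC(OO1)O2 | intermediate
3 | 6-oxoheptanal | CC(=O)CCCCC=O | intermediate
4 | 2-methylidene-6-oxoheptanal | C=C(C=O)CCCC(C)=O | intermediate
5 | 7-hydroxy-6-methylidene-8-nitrooctan-2-one (racemic) | C=C(CCCC(C)=O)C(O)C[N+](=O)[O-] | intermediate
6 | 3-methylidene-1-nitro-7-oxooctan-2-yl methanesulfonate (racemic) | C=C(CCCC(C)=O)C(OS(C)(=O)=O)C[N+](=O)[O-] | intermediate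
7 | (E)-6-methylidene-8-nitrooct-7-en-2-one | C=C(CCCC(C)=O)/C=C/[N+](=O)[O-] | intermediate
8 | ethyl (Z)-3-iodoacrylate | CCOC(=O)/C=C\I | starting material
9 | (Z)-4-iodobut-3-en-2-one | CC(=O)/C=C\I | intermediate
10 | (Z)-4-iodo-2-methylbut-3-en-2-ol | CC(C)(O)/C=C\I | intermediate
11 | (E)-pent-2-en-4-yn-1-ol | C#C/C=C/CO | starting material
12 | (2E,6Z)-8-methylnona-2,6-dien-4-yne-1,8-diol | OC/C=C/C#C/C=C\C(C)(C)O | intermediate
13 | (2E,6Z)-8-hydroxy-8-methylnona-2,6-dien-4-ynal | O=C/C=C/C#C/C=C\C(C)(C)O | intermediate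
14 | methyl (3S,4R)-3-[(3Z)-5-hydroxy-5-methylhex-3-en-1-yn-1-yl]-5-methylidene-4-(nitromethyl)-9-oxodecanoate | C=C(CCCC(C)=O)[C@H](C[N+](=O)[O-])[C@H](CC(=O)OC)C#C/C=C\C(C)(C)O | intermediate
15 | (3S,4R)-3-[(3Z)-5-hydroxy-5-methylhex-3-en-1-yn-1-yl]-5-methylidene-4-(nitromethyl)decane-1,9-diol (C9 epimers) | C=C(CCCC(C)O)[C@H](C[N+](=O)[O-])[C@H](CCO)C#C/C=C\C(C)(C)O | intermediate
16 | (3S,4R)-3-[(3Z)-5-hydroxy-5-methylhex-3-en-1-yn-1-yl]-5-methylidene-4-(nitromethyl)-9-oxodecanal | C=C(CCCC(C)=O)[C@H](C[N+](=O)[O-])[C@H](CC=O)C#C/C=C\C(C)(C)O | intermediate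
17 | (3S,4R)-3-[(E)-(5,5-dimethylfuran-2(5H)-ylidene)(iodo)methyl]-5-methylidene-4-(nitromethyl)-9-oxodecanal | C=C(CCCC(C)=O)[C@H](C[N+](=O)[O-])[C@H](CC=O)/C(I)=C1/C=CC(C)(C)O1 | intermediate
18 | (3S,4R)-3-[(1E)-1-(5,5-dimethylfuran-2(5H)-ylidene)-2-oxoethyl]-5-methylidene-4-(nitromethyl)-9-oxodecanal | C=C(CCCC(C)=O)[C@H](C[N+](=O)[O-])[C@H](CC=O)/C(C=O)=C1/C=CC(C)(C)O1 | intermediate
19 | (3S,4R)-3-[(1E)-1-(5,5-dimethylfuran-2(5H)-ylidene)-2-oxoethyl]-4-[(hydroxyimino)(nitro)methyl]-5-methylidene-9-oxodecanal (nitrolic acid) | C=C(CCCC(C)=O)[C@H](C(=NO)[N+](=O)[O-])[C@H](CC=O)/C(C=O)=C1/C=CC(C)(C)O1 | intermediate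
20 | (2R,3S)-3-[(1E)-1-(5,5-dimethylfuran-2(5H)-ylidene)-2-oxoethyl]-5-oxo-2-(6-oxohept-1-en-2-yl)pentanoic acid (CNP0150297.1) | C=C(CCCC(C)=O)[C@H](C(=O)O)[C@H](CC=O)/C(C=O)=C1/C=CC(C)(C)O1 | target

**Totals**
Total step count: 11.
Longest linear sequence: 8 steps (1, 2, 3, 7, 8, 9, 10, 11). The arm 4, 5, 6, 7–11 is equally long.

**Three steps most likely to fail**

**Step 7.** Several things can go wrong with this coupling.
- The extended enynal may react through its distal alkyne carbon.
- The free carbinol may close by 1,6-oxa-Michael addition onto the activated enyne.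
- The nitrodiene may take 1,6-attack at its terminal CH2, polymerise, or trap the carbene.
- The dr and ee are untested for an alkynyl enal.

The fallback leaves the carbinol tail off during the polarity-reversed coupling and attaches it afterwards. It sets out from nitrodiene 7. Commercial 3-(trimethylsilyl)propynal is homologated with Ph3P=CHCHO (toluene, rt) to (E)-5-(trimethylsilyl)pent-2-en-4-ynal F1, whose silyl cap blocks the distal carbon. The same carbene-catalysed addition of F1 to 7 in THF/MeOH gives methyl (3S,4R)-5-methylidene-4-(nitromethyl)-9-oxo-3-[(trimethylsilyl)ethynyl]decanoate F2. Buffered TBAF/AcOH then gives methyl (3S,4R)-3-ethynyl-5-methylidene-4-(nitromethyl)-9-oxodecanoate F3. Sonogashira coupling of F3 with iodide 10 comes back to the route at 14.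

**Step 10.** The labile β-iodo enol ether may decompose, the hindered vinyl iodide may be reduced instead of carbonylated, or Bu3SnH with palladium may attack the enal. The fallback replaces the halogen/carbonylation logic by polar formylation of an enol ether. It sets out from 16. AgOTf (5 mol %, CH2Cl2, rt, dark) cycloisomerises the Z-enynol to (3S,4R)-3-[(Z)-(5,5-dimethylfuran-2(5H)-ylidene)methyl]-5-methylidene-4-(nitromethyl)-9-oxodecanal F4. (Chloromethylene)dimethyliminium chloride at 0 °C attacks the nucleophilic exocyclic carbon (Vilsmeier–Haack formylation) to give the vinylogous iminium chloride F5. Aqueous NaOAc hydrolyses F5, and the fallback comes back at 18. In this case the alkene geometry is under thermodynamic control and no longer set mechanistically.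

**Step 11.** The nitronate may close onto the C1 aldehyde (5-exo Henry reaction), or the enolisable aldehyde may be nitrosated. The fallback masks that aldehyde before the ring and the acid are made. It sets out from 16. HC(OMe)3 with catalytic PPTS in MeOH gives the C1 dimethyl acetal of 16 F6, with the methyl ketone left free. NIS gives the corresponding E-iodoalkylidene dihydrofuran acetal F7, and Pd(PPh3)4/CO/Bu3SnH gives the formyl acetal F8. NaNO2/AcOH/DMSO gives the acid acetal F9, and AcOH/THF/H2O at 35 °C releases the aldehyde, coming back at 20.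

**Further compounds**
F1 | step 7 | (E)-5-(trimethylsilyl)pent-2-en-4-ynal | C[Si](C)(C)C#C/C=C/C=O
F2 | step 7 | methyl (3S,4R)-5-methylidene-4-(nitromethyl)-9-oxo-3-[(trimethylsilyl)ethynyl]decanoate | C=C(CCCC(C)=O)[C@H](C[N+](=O)[O-])[C@H](CC(=O)OC)C#C[Si](C)(C)C
F3 | step 7 | methyl (3S,4R)-3-ethynyl-5-methylidene-4-(nitromethyl)-9-oxodecanoate | C=C(CCCC(C)=O)[C@H](C[N+](=O)[O-])[C@H](CC(=O)OC)C#C
F4 | step 10 | (3S,4R)-3-[(Z)-(5,5-dimethylfuran-2(5H)-ylidene)methyl]-5-methylidene-4-(nitromethyl)-9-oxodecanal | C=C(CCCC(C)=O)[C@H](C[N+](=O)[O-])[C@H](CC=O)/C=C1/C=CC(C)(C)O1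
F5 | step 10 | N,N-dimethyliminium chloride of 18 at the ylidene formyl group | C=C(CCCC(C)=O)[C@H](C[N+](=O)[O-])[C@H](CC=O)/C(C=[N+](C)C)=C1/C=CC(C)(C)O1.[Cl-]
F6 | step 11 | C1 dimethyl acetal of 16 | C=C(CCCC(C)=O)[C@H](C[N+](=O)[O-])[C@H](CC(OC)OC)C#C/C=C\C(C)(C)O
F7 | step 11 | C1 dimethyl acetal of 17 | C=C(CCCC(C)=O)[C@H](C[N+](=O)[O-])[C@H](CC(OC)OC)/C(I)=C1/C=CC(C)(C)O1
F8 | step 11 | C1 dimethyl acetal of 18 | C=C(CCCC(C)=O)[C@H](C[N+](=O)[O-])[C@H](CC(OC)OC)/C(C=O)=C1/C=CC(C)(C)O1
F9 | step 11 | C5 dimethyl acetal of 20 | C=C(CCCC(C)=O)[C@H](C(=O)O)[C@H](CC(OC)OC)/C(C=O)=C1/C=CC(C)(C)O1
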